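**Retrosynthetic overview**
1. Target 17 is 2,3,4-tribromo-6-(2,4-dibromophenoxy)phenol. The plan rests on ring A, where C1 (OH), C2 (O-aryl) and C3 (H) are followed by three adjacent C–Br carbons, C4, C5 and C6.
2. Last disconnection: the two C–Br bonds of ring B (para, then ortho to the ether oxygen), by electrophilic bromination of phenol 15.
3. The C1–OH bond is traced back to a C1–Br bond in 12 (oxygen-guided Br/Mg exchange, borylation, oxidation).
4. Ring A, the only ring formed, is opened at C1–C2 and C3–C4: Diels–Alder reaction of tetrabromothiophene 1,1-dioxide 3 with phenoxyacetylene 10, then loss of SO2.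
5. Ring B is bought as phenol; 3 comes from tetrabromothiophene by S-oxidation, 10 from phenol and trichloroethylene.

Key step: step 4

Remark: phenoxyacetylene 10 is a labile terminal ynol ether and is assumed to be carried into step 4 as a freshly made solution, without storage.

**Step 1**
Reactants: 1 2,3,4,5-tetrabromothiophene
Product: 3 2,3,4,5-tetrabromothiophene 1,1-dioxide, via tetrabromothiophene 1-oxide 2 (not isolated)
Conditions: H2O2·urea, (CF3CO)2O, CH2Cl2, 0 → 40 °C
Reagents that add atoms: trifluoroperacetic acid, OOC(=O)C(F)(F)F (formed in the flask from urea–hydrogen peroxide, NC(N)=O.OO, and trifluoroacetic anhydride)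
Why: Peroxytrifluoroacetic acid is electrophilic enough to oxidise the electron-poor sulfur twice (sulfide to sulfoxide to sulfone), and the four bromines keep the non-aromatic sulfoxide and sulfone from dimerising.

**Step 2**
Reactants: 4 phenol; 5 trichloroethylene
Product: 7 (E)-1,2-dichlorovinyl phenyl ether, via dichloroacetylene 6 (not isolated)
Conditions: K2CO3, DMF, 70 °C
Reagents that add atoms: none
Why: Carbonate eliminates HCl from trichloroethylene to dichloroacetylene, and phenoxide adds to this haloalkyne in anti fashion (nucleophilic addition), which fixes the E geometry of the enol ether.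

**Step 3**
Reactants: 7 (E)-1,2-dichlorovinyl phenyl ether
Product: 10 phenoxyacetylene (ethynyl phenyl ether), via chloro(phenoxy)acetylene 8 (not isolated), via lithium phenoxyacetylide 9 (not isolated)
Conditions: n-C4H9Li (2.2 equiv), Et2O, −78 → −40 °C; H2O, −78 → 0 °C; dried, concentrated cold, taken up in toluene and used at once
Reagents that add atoms: none
Why: n-C4H9Li removes the vinylic proton, elimination of LiCl gives the chloroalkyne, chlorine/lithium exchange with the second equivalent gives the acetylide, and water protonates it (the dehydrochlorination/halogen–lithium exchange route to ynol ethers).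

**Step 4**
Reactants: 3 2,3,4,5-tetrabromothiophene 1,1-dioxide; 10 phenoxyacetylene (1.3 equiv)
Product: 12 1,2,3,4-tetrabromo-5-phenoxybenzene, via thiabicycloheptadiene dioxide adduct 11 (not isolated)
Conditions: toluene, 25 → 60 °C, slow N2 stream to carry off SO2
Reagents that add atoms: none
Why: The sulfone and four bromines lower the LUMO of the non-aromatic diene 3 while the oxygen lone pair raises the HOMO of ynol ether 10, so an inverse-electron-demand [4+2] cycloaddition, probably asynchronous with the C3–C4 bond from the terminal alkyne carbon leading, should give the 7-thiabicyclo[2.2.1]hepta-2,5-diene 7,7-dioxide 11. Cheletropic loss of SO2 from 11, driven by aromatisation, then delivers arene 12; the closest known reaction type is the cycloaddition of tetrahalothiophene 1,1-dioxides with alkynes to give tetrahalobenzenes. Ring A, a six-membered carbocycle, is closed by this intermolecular [4+2] cycloaddition, which forms C1–C2 and C3–C4, and is made aromatic by the extrusion. No stereocentre is carried forward, since the two bridgehead carbons of racemic 11 become sp2 when SO2 leaves. No regiochemistry has to be controlled, because the two diene termini of 3 are equivalent by symmetry and either orientation of 10 leads to the same arene. The chemoselectivity needed, cross-cycloaddition ahead of self-reaction of either partner, is secured by the complementary polarity of the pair and by the full substitution of 3, while the halogen-free ring B and the aromatic product 12 are inert to 3.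

**Step 5**
Reactants: 12 1,2,3,4-tetrabromo-5-phenoxybenzene
Product: 15 2,3,4-tribromo-6-phenoxyphenol, via bis(aryl)magnesium 13 (not isolated), via dimethyl arylboronate 14 (not isolated)
Conditions: sBu2Mg·2LiOCH2CH(C2H5)C4H9 (0.6 equiv), toluene, −40 °C; B(OMe)3, −40 → 0 °C; AcOH, 30% H2O2, 0 → 20 °C
Reagents that add atoms: hydrogen peroxide, OO
Why: In donor-free toluene the lithium alkoxide–magnesium reagent can bind only the diaryl ether oxygen, so the Br/Mg exchange (complex-induced proximity) should be delivered to the adjacent C1–Br rather than to the three other bromines, ring B has no halogen to compete, and borate trapping followed by peroxide-induced 1,2-aryl shift (boronate oxidation) turns C–Mg into C–OH.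

**Step 6**
Reactants: 15 2,3,4-tribromo-6-phenoxyphenol
Product: 17 2,3,4-tribromo-6-(2,4-dibromophenoxy)phenol, via 4-bromophenoxy intermediate 16 (not isolated)
Conditions: Br2 (2.1 equiv), AcOH, 20 → 50 °C
Reagents that add atoms: bromine, BrBr
Why: Electrophilic aromatic bromination should go para and then ortho to the ether oxygen on ring B, since on ring A every position ortho or para to OH is occupied and the lone C3–H is meta to OH and deactivated by three bromines.

**Compound list**
1 | 2,3,4,5-tetrabromothiophene | Brc1sc(Br)c(Br)c1Br | starting material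
2 | 2,3,4,5-tetrabromothiophene 1-oxide | O=S1C(Br)=C(Br)C(Br)=C1Br | intermediate (not isolated)
3 | 2,3,4,5-tetrabromothiophene 1,1-dioxide | O=S1(=O)C(Br)=C(Br)C(Br)=C1Br | intermediate
4 | phenol | Oc1ccccc1 | starting material
5 | trichloroethylene | ClC=C(Cl)Cl | starting material
6 | dichloroacetylene | ClC#CCl | intermediate (not isolated)
7 | (E)-1,2-dichlorovinyl phenyl ether | Cl/C=C(/Cl)Oc1ccccc1 | intermediate
8 | chloro(phenoxy)acetylene | ClC#COc1ccccc1 | intermediate (not isolated)
9 | lithium phenoxyacetylide | [Li]C#COc1ccccc1 | intermediate (not isolated)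
10 | phenoxyacetylene | C#COc1ccccc1 | intermediate
11 | 1,4,5,6-tetrabromo-2-phenoxy-7-thiabicyclo[2.2.1]hepta-2,5-diene 7,7-dioxide (racemic, one enantiomer written; bridgeheads tied cis by the SO2 bridge) | Br[C@@]12C(Br)=C(Br)[C@@](Br)(C=C1Oc1ccccc1)S2(=O)=O | intermediate (not isolated)
12 | 1,2,3,4-tetrabromo-5-phenoxybenzene | Brc1cc(Oc2ccccc2)c(Br)c(Br)c1Br | intermediate
13 | bis(2,3,4-tribromo-6-phenoxyphenyl)magnesium (as its complex with two lithium 2-ethylhexoxide units) | Brc1cc(Oc2ccccc2)c([Mg]c2c(Oc3ccccc3)cc(Br)c(Br)c2Br)c(Br)c1Br | intermediate (not isolated)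
14 | dimethyl (2,3,4-tribromo-6-phenoxyphenyl)boronate | COB(OC)c1c(Oc2ccccc2)cc(Br)c(Br)c1Br | intermediate (not isolated)
15 | 2,3,4-tribromo-6-phenoxyphenol | Oc1c(Oc2ccccc2)cc(Br)c(Br)c1Br | intermediate
16 | 2,3,4-tribromo-6-(4-bromophenoxy)phenol | Oc1c(Oc2ccc(Br)cc2)cc(Br)c(Br)c1Br | intermediate (not isolated)
17 | 2,3,4-tribromo-6-(2,4-dibromophenoxy)phenol | Oc1c(Oc2ccc(Br)cc2Br)cc(Br)c(Br)c1Br | target

**Step count**
Total: 6 steps. Longest linear sequence: 5 steps (steps 2, 3, 4, 5, 6 from phenol); the branch from 1 joins at step 4.

**Steps most likely to fail**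

1. Step 5. The exchange may lose site selectivity: the two bromines flanked by bromine on both sides (at C5 and C6) are inductively at least as activated as the C1–Br beside the ether oxygen, and the aryl–Mg species may also scramble by transfer to unreacted 12. The fallback lets a C–H bond mark C1 instead of choosing among four bromines. It sets out from phenoxyacetylene 10. Cycloaddition with 3,4-dibromothiophene 1,1-dioxide F1 (from commercial 3,4-dibromothiophene by the oxidation of step 1, used fresh and cold) should give, through 5,6-dibromo-2-phenoxy-7-thiabicyclo[2.2.1]hepta-2,5-diene 7,7-dioxide F2 (not isolated), 1,2-dibromo-4-phenoxybenzene F3. This is the same ring A closure with hydrogen at C1 and C4. LiN(iPr)2 in THF at −78 °C should remove the one proton flanked by the ether oxygen and a bromine (C1–H) to give (2,3-dibromo-6-phenoxyphenyl)lithium F4. B(OMe)3 gives dimethyl (2,3-dibromo-6-phenoxyphenyl)boronate F5, and AcOH/H2O2 gives 2,3-dibromo-6-phenoxyphenol F6. One equivalent of Br2 in AcOH at 0 °C then brominates para to the hydroxyl (C4), and the route is rejoined at 15.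

2. Step 4. The terminal ynol ether may oligomerise, hydrate with adventitious acid from SO2, or add stepwise to the vinyl sulfone faster than it undergoes the concerted cycloaddition. The fallback replaces it by a robust C-silyl ynol ether and removes silicon afterwards. It sets out from dichlorovinyl ether 7. Lithium acetylide 9 is quenched with Me3SiCl instead of water to give trimethyl(phenoxyethynyl)silane F7, which can be distilled and heated. Cycloaddition with 3 in toluene at 80–110 °C should give, through 1,4,5,6-tetrabromo-2-phenoxy-3-(trimethylsilyl)-7-thiabicyclo[2.2.1]hepta-2,5-diene 7,7-dioxide F8 (not isolated), (2,3,4,5-tetrabromo-6-phenoxyphenyl)trimethylsilane F9. Bu4NF in wet THF should then cleave the C–Si bond (protodesilylation through an aryl anion stabilised by the flanking Br and O), and the route is rejoined at 12.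

3. Step 6. The second, ortho bromination of ring B may stall, and forcing it may cause over-bromination or ipso attack and oxidation of the electron-rich phenol ring. The fallback masks the phenol so that ring A is switched off and a Lewis acid can be used. It sets out from 15. Ac2O/pyridine gives 2,3,4-tribromo-6-phenoxyphenyl acetate F10. Br2 (2.1 equiv) with catalytic FeBr3 in CH2Cl2 should brominate ring B through 2,3,4-tribromo-6-(4-bromophenoxy)phenyl acetate F11 (not isolated) to 2,3,4-tribromo-6-(2,4-dibromophenoxy)phenyl acetate F12. K2CO3 in MeOH cleaves the acetate, and the route is rejoined at 17.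

**Further compounds**
F1 | step 5 | 3,4-dibromothiophene 1,1-dioxide | O=S1(=O)C=C(Br)C(Br)=C1
F2 | step 5 | 5,6-dibromo-2-phenoxy-7-thiabicyclo[2.2.1]hepta-2,5-diene 7,7-dioxide (racemic, one enantiomer written) | [C@@H]12C(Br)=C(Br)[C@@H](C=C1Oc1ccccc1)S2(=O)=O
F3 | step 5 | 1,2-dibromo-4-phenoxybenzene | Brc1ccc(Oc2ccccc2)cc1Br
F4 | step 5 | (2,3-dibromo-6-phenoxyphenyl)lithium | [Li]c1c(Oc2ccccc2)ccc(Br)c1Br
F5 | step 5 | dimethyl (2,3-dibromo-6-phenoxyphenyl)boronate | COB(OC)c1c(Oc2ccccc2)ccc(Br)c1Br
F6 | step 5 | 2,3-dibromo-6-phenoxyphenol | Oc1c(Oc2ccccc2)ccc(Br)c1Br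
F7 | step 4 | trimethyl(phenoxyethynyl)silane | C[Si](C)(C)C#COc1ccccc1
F8 | step 4 | 1,4,5,6-tetrabromo-2-phenoxy-3-(trimethylsilyl)-7-thiabicyclo[2.2.1]hepta-2,5-diene 7,7-dioxide (racemic, one enantiomer written) | Br[C@@]12C(Br)=C(Br)[C@@](Br)(C([Si](C)(C)C)=C1Oc1ccccc1)S2(=O)=O
F9 | step 4 | (2,3,4,5-tetrabromo-6-phenoxyphenyl)trimethylsilane | C[Si](C)(C)c1c(Br)c(Br)c(Br)c(Br)c1Oc1ccccc1
F10 | step 6 | 2,3,4-tribromo-6-phenoxyphenyl acetate | CC(=O)Oc1c(Oc2ccccc2)cc(Br)c(Br)c1Br
F11 | step 6 | 2,3,4-tribromo-6-(4-bromophenoxy)phenyl acetate | CC(=O)Oc1c(Oc2ccc(Br)cc2)cc(Br)c(Br)c1Br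
F12 | step 6 | 2,3,4-tribromo-6-(2,4-dibromophenoxy)phenyl acetate | CC(=O)Oc1c(Oc2ccc(Br)cc2Br)cc(Br)c(Br)c1Br
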